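**Plan** (locants: tetrahydronaphthalene numbering of the target; C2 CO2Me, C3 OMe, C4 OH, C5 CH–CH3, C6/C7 CH2, C8 CH–side chain, side chain C1′–C7′)
1. Retrosynthesis: first the two O-benzyl groups are cut, then in one operation the C6–C7 ring bond and the C5–CH3 bond, which leads back to an open-chain aryl(vinyl) carboxylic acid. Next come the aryl–C8 bond (Rh 1,4-addition to a chiral enoate), the aryl–C5 bond (Claisen) and the enoate C=C (cross-metathesis).
2. Forward: the enoate comes from (S)-citronellyl bromide (steps 1–5) and the arylboronate from methyl 2,3-dihydroxybenzoate (steps 6–11). They are joined in step 12 and trimmed to the vinyl acid (steps 13–14). The cyclohexane ring, the only ring that is built, closes in step 15, and step 16 deprotects.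
3. Enabling feature: the two arms sit on adjacent carbons of the benzene ring (future C4a and C8a), and the vinyl-bearing carbon (future C4a) is para to the ester-bearing carbon C2. The vinyl group is therefore a vinylogous acrylate: a primary radical made by decarboxylation of the CH2CO2H arm adds 6-endo to its terminal carbon, and the benzylic radical at future C5 is methylated on nickel.
4. Stereochemistry: C2′ comes from (S)-citronellyl bromide, C6′ from a Ru–BINAP hydrogenation, and C8 from the ligand-controlled Rh addition. C5 is set in the key step by the C8 centre, with CH3 entering anti to the side chain (5,8-trans).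

Key step: step 15

Remark: the target is read as the 5,8-trans tetralin (5R,8S) with a (2S,6S) side chain; the ligand enantiomers in steps 2 and 12 are assigned from the usual facial models for Ru–BINAP (geraniol) and Rh–BINAP ((E)-enoates).

Step 1
Reactants: 1 (S)-citronellyl bromide [(6S)-8-bromo-2,6-dimethyloct-2-ene]
Product: 2 (2E,6S)-8-bromo-2,6-dimethyloct-2-en-1-ol
Conditions: SeO2 (cat.), t-BuOOH, CH2Cl2, 0 °C to rt
Reagents that add atoms: tert-butyl hydroperoxide CC(C)(C)OO (oxygen atom, relayed through selenium dioxide O=[Se]=O)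
Why: Sharpless SeO2/t-BuOOH allylic oxidation (ene reaction, then [2,3]-shift) should hydroxylate the (E)-methyl group of the trisubstituted alkene and leave the primary bromide and the stereocentre untouched.

Step 2
Reactants: 2 (2E,6S)-8-bromo-2,6-dimethyloct-2-en-1-ol
Product: 3 (2S,6S)-8-bromo-2,6-dimethyloctan-1-ol
Conditions: Ru(OAc)2[(S)-BINAP] (1 mol%), H2 (30 bar), MeOH, rt
Reagents that add atoms: none
Why: Hydroxyl-directed Ru–BINAP asymmetric hydrogenation (Noyori type) of the trisubstituted allylic alcohol should set C2 as S under ligand control, the (S)-ligand being assigned from the geraniol facial model, with no other alkene present and the C–Br bond inert.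

Step 3
Reactants: 3 (2S,6S)-8-bromo-2,6-dimethyloctan-1-ol
Product: 4 (2S,6S)-2,6-dimethyloct-7-en-1-ol
Conditions: KOt-Bu (2.2 equiv), DMSO, rt
Reagents that add atoms: none
Why: E2 dehydrobromination of the primary bromide by a hindered base should give the terminal alkene, the product alkoxide being a spectator and neither stereocentre lying next to an acidic site.

Step 4
Reactants: 4 (2S,6S)-2,6-dimethyloct-7-en-1-ol
Product: 5 benzyl (2S,6S)-2,6-dimethyloct-7-en-1-yl ether
Conditions: NaH, BnBr, n-Bu4NI (cat.), THF, 0 °C to rt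
Reagents that add atoms: benzyl bromide BrCc1ccccc1
Why: Williamson etherification protects the primary alcohol as a benzyl ether that survives the later acidic, basic and organometallic steps and falls in the final hydrogenolysis.

Step 5
Reactants: 5 benzyl (2S,6S)-2,6-dimethyloct-7-en-1-yl ether
Product: 6 tert-butyl (2E,4S,8S)-9-(benzyloxy)-4,8-dimethylnon-2-enoate
Conditions: tert-butyl acrylate (3 equiv), second-generation Hoveyda–Grubbs catalyst (3 mol%), CH2Cl2, 40 °C
Reagents that add atoms: tert-butyl acrylate C=CC(=O)OC(C)(C)C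
Why: Olefin cross-metathesis of a terminal alkene with an acrylate should give the (E)-enoate selectively without touching the γ-stereocentre.

Step 6
Reactants: 7 methyl 2,3-dihydroxybenzoate
Product: 8 methyl 5-bromo-2,3-dihydroxybenzoate
Conditions: Br2 (1.0 equiv), AcOH, 15 °C
Reagents that add atoms: bromine BrBr
Why: Electrophilic aromatic bromination should enter C5, para to the 2-hydroxyl and meta to the ester, the position also taken by nitration and sulfonation of this ring system.

Step 7
Reactants: 8 methyl 5-bromo-2,3-dihydroxybenzoate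
Product: 9 methyl 3-(allyloxy)-5-bromo-2-hydroxybenzoate
Conditions: allyl bromide (1.05 equiv), K2CO3 (1.1 equiv), acetone, 40 °C
Reagents that add atoms: allyl bromide C=CCBr
Why: Williamson allylation with one equivalent of base should alkylate the 3-hydroxyl only, because the 2-hydroxyl is held in a hydrogen bond to the ester carbonyl.

Step 8
Reactants: 9 methyl 3-(allyloxy)-5-bromo-2-hydroxybenzoate
Product: 10 methyl 3-(allyloxy)-5-bromo-2-methoxybenzoate
Conditions: MeI, K2CO3, DMF, 50 °C
Reagents that add atoms: iodomethane CI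
Why: Williamson O-methylation of the remaining hydrogen-bonded phenol under more forcing conditions fixes the 2-methoxy group of the target.

Step 9
Reactants: 10 methyl 3-(allyloxy)-5-bromo-2-methoxybenzoate
Product: 11 methyl 4-allyl-5-bromo-3-hydroxy-2-methoxybenzoate
Conditions: PhNEt2, 190 °C
Reagents that add atoms: none
Why: Thermal aromatic Claisen rearrangement ([3,3]-sigmatropic shift, then tautomerisation) should move the allyl group to C4, the only open ortho position, placing a carbon substituent between the phenol and the bromide.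

Step 10
Reactants: 11 methyl 4-allyl-5-bromo-3-hydroxy-2-methoxybenzoate
Product: 12 methyl 4-allyl-3-(benzyloxy)-5-bromo-2-methoxybenzoate
Conditions: BnBr, K2CO3, DMF, 60 °C
Reagents that add atoms: benzyl bromide BrCc1ccccc1
Why: Williamson benzylation masks the phenol for the organometallic steps and keeps it distinct from the methyl ether.

Step 11
Reactants: 12 methyl 4-allyl-3-(benzyloxy)-5-bromo-2-methoxybenzoate
Product: 13 methyl 4-allyl-3-(benzyloxy)-2-methoxy-5-(4,4,5,5-tetramethyl-1,3,2-dioxaborolan-2-yl)benzoate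
Conditions: B2pin2, Pd(dppf)Cl2 (3 mol%), KOAc, dioxane, 90 °C
Reagents that add atoms: bis(pinacolato)diboron CC1(C)OB(OC1(C)C)B1OC(C)(C)C(C)(C)O1
Why: Miyaura borylation turns the aryl bromide into the boronate needed for the conjugate addition, the ester and the allyl group being tolerated under the weak base KOAc.

Step 12
Reactants: 13 methyl 4-allyl-3-(benzyloxy)-2-methoxy-5-(4,4,5,5-tetramethyl-1,3,2-dioxaborolan-2-yl)benzoate; 6 tert-butyl (2E,4S,8S)-9-(benzyloxy)-4,8-dimethylnon-2-enoate
Product: 14 tert-butyl (3S,4S,8S)-3-[2-allyl-3-(benzyloxy)-4-methoxy-5-(methoxycarbonyl)phenyl]-9-(benzyloxy)-4,8-dimethylnonanoate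
Conditions: [RhCl(C2H4)2]2 (3 mol%), (S)-BINAP (7 mol%), K3PO4 (aq, 0.5 equiv), dioxane/H2O, 60 °C, 13 in excess
Reagents that add atoms: none
Why: Hayashi–Miyaura rhodium-catalysed asymmetric 1,4-addition should deliver the aryl group to the 2si face of the (E)-enoate under control of (S)-BINAP, which sets the benzylic centre as S irrespective of the neighbouring methyl-bearing centre.

Step 13
Reactants: 14 tert-butyl (3S,4S,8S)-3-[2-allyl-3-(benzyloxy)-4-methoxy-5-(methoxycarbonyl)phenyl]-9-(benzyloxy)-4,8-dimethylnonanoate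
Product: 15 (3S,4S,8S)-3-[2-allyl-3-(benzyloxy)-4-methoxy-5-(methoxycarbonyl)phenyl]-9-(benzyloxy)-4,8-dimethylnonanoic acid
Conditions: TFA, CH2Cl2, 0 °C to rt
Reagents that add atoms: none
Why: Acidolysis of the tert-butyl ester (loss of 2-methylpropene) frees the aliphatic acid while the aryl methyl ester, both benzyl ethers and the allyl group persist.

Step 14
Reactants: 15 (3S,4S,8S)-3-[2-allyl-3-(benzyloxy)-4-methoxy-5-(methoxycarbonyl)phenyl]-9-(benzyloxy)-4,8-dimethylnonanoic acid
Product: 17 (3S,4S,8S)-9-(benzyloxy)-3-[3-(benzyloxy)-2-ethenyl-4-methoxy-5-(methoxycarbonyl)phenyl]-4,8-dimethylnonanoic acid, via (E)-propenyl acid 16 (not isolated)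
Conditions: [Pd(μ-Br)(P(t-Bu)3)]2 (1 mol%), second-generation Hoveyda–Grubbs catalyst (5 mol%), ethylene (10 bar), THF, 50 °C
Reagents that add atoms: ethylene C=C
Why: Isomerising ethenolysis, a tandem of Pd–H double-bond migration into conjugation with the ring and Ru-carbene cross-metathesis with ethylene, should shorten the allyl group to the vinyl group, and both catalysts tolerate free carboxylic acids.

Step 15
Reactants: 17 (3S,4S,8S)-9-(benzyloxy)-3-[3-(benzyloxy)-2-ethenyl-4-methoxy-5-(methoxycarbonyl)phenyl]-4,8-dimethylnonanoic acid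
Product: 19 methyl (5R,8S)-4-(benzyloxy)-8-[(2S,6S)-7-(benzyloxy)-6-methylheptan-2-yl]-3-methoxy-5-methyl-5,6,7,8-tetrahydronaphthalene-2-carboxylate, via N-acyloxyphthalimide ester 18 (not isolated)
Conditions: N-hydroxyphthalimide, DIC, DMAP (cat.), THF, rt; then NiCl2·glyme (10 mol%), 4,4′-di-tert-butyl-2,2′-bipyridine (20 mol%), Me2Zn (3 equiv, slow addition), THF/DMF, rt
Reagents that add atoms: dimethylzinc C[Zn]C; N-hydroxyphthalimide ON1C(=O)c2ccccc2C1=O (atoms in 18 only)
Why: Proposed new method: Single-electron reduction of ester 18 by low-valent nickel releases CO2 and a primary radical at the CH2 group next to the benzylic stereocentre; this radical adds to the terminal carbon of the ortho vinyl group, the resulting benzylic radical is captured by a CH3–nickel species formed from Me2Zn, and reductive elimination from trivalent nickel forms the C5–CH3 bond. The closest known reaction types are the nickel-catalysed decarboxylative alkyl–alkyl Negishi coupling of redox-active esters, for which 5-exo radical cyclisation before coupling is documented, and the nickel-catalysed dialkylation of vinylarenes with alkyl halides and alkylzinc reagents; a 6-endo closure ended by methylation of a secondary benzylic radical has not been shown. The cyclohexane ring closes in the 6-endo-trig mode, preferred over 5-exo because the vinyl group is a vinylogous acrylate (its ring carbon is para to the ester-bearing carbon), so the nucleophilic radical attacks the terminal carbon and gives a benzylic radical conjugated to the ester. The new stereocentre C5 is controlled by C8: the branched side chain sits pseudoaxial to avoid the peri C1–H and shields one face, so the bulky ligated nickel should bind the opposite face and deliver CH3 with retention, giving the 5,8-trans (5R) product with both groups pseudoaxial, which also relieves peri strain between C5–CH3 and the C4 benzyloxy group. The step needs ring closure to outrun direct methylation of the primary radical and β-hydride loss at the benzylic nickel stage; low nickel loading, slow addition of Me2Zn and the fast, polarity-matched cyclisation should secure this.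

Step 16
Reactants: 19 methyl (5R,8S)-4-(benzyloxy)-8-[(2S,6S)-7-(benzyloxy)-6-methylheptan-2-yl]-3-methoxy-5-methyl-5,6,7,8-tetrahydronaphthalene-2-carboxylate
Product: 20 methyl (5R,8S)-4-hydroxy-8-[(2S,6S)-7-hydroxy-6-methylheptan-2-yl]-3-methoxy-5-methyl-5,6,7,8-tetrahydronaphthalene-2-carboxylate (target)
Conditions: H2 (1 atm), Pd(OH)2 on carbon, EtOAc/MeOH, rt
Reagents that add atoms: none
Why: Hydrogenolysis cleaves both benzyl ethers at once and leaves the methyl ester, the methyl ether and the four stereocentres untouched.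

**Compound list**
1 | (S)-citronellyl bromide, (6S)-8-bromo-2,6-dimethyloct-2-ene | BrCC[C@@H](C)CCC=C(C)C | starting material
2 | (2E,6S)-8-bromo-2,6-dimethyloct-2-en-1-ol | BrCC[C@@H](C)CC/C=C(\C)CO | intermediate
3 | (2S,6S)-8-bromo-2,6-dimethyloctan-1-ol | BrCC[C@@H](C)CCC[C@H](C)CO | intermediate
4 | (2S,6S)-2,6-dimethyloct-7-en-1-ol | C=C[C@@H](C)CCC[C@H](C)CO | intermediate
5 | benzyl (2S,6S)-2,6-dimethyloct-7-en-1-yl ether | C=C[C@@H](C)CCC[C@H](C)COCc1ccccc1 | intermediate
6 | tert-butyl (2E,4S,8S)-9-(benzyloxy)-4,8-dimethylnon-2-enoate | CC(C)(C)OC(=O)/C=C/[C@@H](C)CCC[C@H](C)COCc1ccccc1 | intermediate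
7 | methyl 2,3-dihydroxybenzoate | COC(=O)c1cccc(O)c1O | starting material
8 | methyl 5-bromo-2,3-dihydroxybenzoate | COC(=O)c1cc(Br)cc(O)c1O | intermediate
9 | methyl 3-(allyloxy)-5-bromo-2-hydroxybenzoate | COC(=O)c1cc(Br)cc(OCC=C)c1O | intermediate
10 | methyl 3-(allyloxy)-5-bromo-2-methoxybenzoate | COC(=O)c1cc(Br)cc(OCC=C)c1OC | intermediate
11 | methyl 4-allyl-5-bromo-3-hydroxy-2-methoxybenzoate | COC(=O)c1cc(Br)c(CC=C)c(O)c1OC | intermediate
12 | methyl 4-allyl-3-(benzyloxy)-5-bromo-2-methoxybenzoate | COC(=O)c1cc(Br)c(CC=C)c(OCc2ccccc2)c1OC | intermediate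
13 | methyl 4-allyl-3-(benzyloxy)-2-methoxy-5-(4,4,5,5-tetramethyl-1,3,2-dioxaborolan-2-yl)benzoate | COC(=O)c1cc(B2OC(C)(C)C(C)(C)O2)c(CC=C)c(OCc2ccccc2)c1OC | intermediate
14 | tert-butyl (3S,4S,8S)-3-[2-allyl-3-(benzyloxy)-4-methoxy-5-(methoxycarbonyl)phenyl]-9-(benzyloxy)-4,8-dimethylnonanoate | COC(=O)c1cc([C@@H](CC(=O)OC(C)(C)C)[C@@H](C)CCC[C@H](C)COCc2ccccc2)c(CC=C)c(OCc2ccccc2)c1OC | intermediate
15 | (3S,4S,8S)-3-[2-allyl-3-(benzyloxy)-4-methoxy-5-(methoxycarbonyl)phenyl]-9-(benzyloxy)-4,8-dimethylnonanoic acid | COC(=O)c1cc([C@@H](CC(=O)O)[C@@H](C)CCC[C@H](C)COCc2ccccc2)c(CC=C)c(OCc2ccccc2)c1OC | intermediate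
16 | (3S,4S,8S)-9-(benzyloxy)-3-{3-(benzyloxy)-4-methoxy-5-(methoxycarbonyl)-2-[(E)-prop-1-enyl]phenyl}-4,8-dimethylnonanoic acid | COC(=O)c1cc([C@@H](CC(=O)O)[C@@H](C)CCC[C@H](C)COCc2ccccc2)c(/C=C/C)c(OCc2ccccc2)c1OC | intermediate
17 | (3S,4S,8S)-9-(benzyloxy)-3-[3-(benzyloxy)-2-ethenyl-4-methoxy-5-(methoxycarbonyl)phenyl]-4,8-dimethylnonanoic acid | COC(=O)c1cc([C@@H](CC(=O)O)[C@@H](C)CCC[C@H](C)COCc2ccccc2)c(C=C)c(OCc2ccccc2)c1OC | intermediate
18 | 1,3-dioxoisoindolin-2-yl (3S,4S,8S)-9-(benzyloxy)-3-[3-(benzyloxy)-2-ethenyl-4-methoxy-5-(methoxycarbonyl)phenyl]-4,8-dimethylnonanoate | COC(=O)c1cc([C@@H](CC(=O)ON2C(=O)c3ccccc3C2=O)[C@@H](C)CCC[C@H](C)COCc2ccccc2)c(C=C)c(OCc2ccccc2)c1OC | intermediate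
19 | methyl (5R,8S)-4-(benzyloxy)-8-[(2S,6S)-7-(benzyloxy)-6-methylheptan-2-yl]-3-methoxy-5-methyl-5,6,7,8-tetrahydronaphthalene-2-carboxylate | COC(=O)c1cc2c(c(OCc3ccccc3)c1OC)[C@H](C)CC[C@H]2[C@@H](C)CCC[C@H](C)COCc1ccccc1 | intermediate
20 | methyl (5R,8S)-4-hydroxy-8-[(2S,6S)-7-hydroxy-6-methylheptan-2-yl]-3-methoxy-5-methyl-5,6,7,8-tetrahydronaphthalene-2-carboxylate | COC(=O)c1cc2c(c(O)c1OC)[C@H](C)CC[C@H]2[C@@H](C)CCC[C@H](C)CO | target

**Totals:** 16 steps in all; longest linear sequence 11 steps (steps 6–16, from 7).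

**Steps most likely to fail**

Step 15 (labelled step). What may go wrong: nickel capture and methylation of the primary radical before ring closure, competing 5-exo closure, β-hydride loss from the benzylic nickel species, or weak facial discrimination in the nickel capture at C5. The fallback uses known chemistry, sets out from 17 and returns at 19. Acid 17 is converted with N-hydroxyphthalimide and DIC into ester 18, which is isolated. Irradiation of 18 with Ru(bpy)3Cl2, Hantzsch ester and i-Pr2NEt (blue LEDs, CH2Cl2) should give, by reductive decarboxylative 6-endo Giese cyclisation with hydrogen-atom transfer to the benzylic radical, the tetralin without the C5 methyl group, methyl (8S)-4-(benzyloxy)-8-[(2S,6S)-7-(benzyloxy)-6-methylheptan-2-yl]-3-methoxy-5,6,7,8-tetrahydronaphthalene-2-carboxylate F1. Deprotonation of F1 at C5 (benzylic and para to the ester, lateral metalation of a p-alkylbenzoate) with lithium 2,2,6,6-tetramethylpiperidide and DMPU in THF at −78 °C, then MeI, should place the methyl group anti to the pseudoaxial C8 side chain and give 19.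

Step 12. What may go wrong: slow insertion of the ortho-substituted aryl–rhodium species into the γ-branched enoate so that protodeboronation wins, or eroded facial selectivity if the γ-centre is mismatched with the ligand. The fallback replaces catalyst control by auxiliary control, sets out from 5 and 12 and returns at 15. Cross-metathesis of 5 with 3-acryloyl-(4S)-4-phenyl-1,3-oxazolidin-2-one (second-generation Hoveyda–Grubbs catalyst) should give (4S)-3-[(2E,4S,8S)-9-(benzyloxy)-4,8-dimethylnon-2-enoyl]-4-phenyl-1,3-oxazolidin-2-one F2. Bromine–magnesium exchange on 12 (i-PrMgCl·LiCl, THF, −30 °C), transmetalation with CuBr·SMe2 and 1,4-addition to F2, anti to the phenyl group of the chelated imide, should give methyl 3-(benzyloxy)-5-{(3S,4S,8S)-9-(benzyloxy)-4,8-dimethyl-1-oxo-1-[(4S)-2-oxo-4-phenyl-1,3-oxazolidin-3-yl]nonan-3-yl}-2-methoxy-4-(prop-2-en-1-yl)benzoate F3. Cleavage of the auxiliary with LiOH/H2O2 gives acid 15.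

Step 14. What may go wrong: stalling of the ethenolysis at the di-ortho-substituted propenyl stage, or decay of the ruthenium carbene in the presence of the palladium hydride. The fallback replaces metathesis by oxidative cleavage and olefination, sets out from 15 and returns at 17. Isomerisation of 15 with RuHCl(CO)(PPh3)3 in toluene at 80 °C gives 16, which is isolated. Cleavage of the propenyl group with OsO4 (cat.), NaIO4 and 2,6-lutidine in dioxane/water should give the aryl aldehyde (3S,4S,8S)-9-(benzyloxy)-3-[3-(benzyloxy)-2-formyl-4-methoxy-5-(methoxycarbonyl)phenyl]-4,8-dimethylnonanoic acid F4. Wittig methylenation with excess Ph3P=CH2 in THF gives 17.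

**Further compounds**
F1 | step 15 | methyl (8S)-4-(benzyloxy)-8-[(2S,6S)-7-(benzyloxy)-6-methylheptan-2-yl]-3-methoxy-5,6,7,8-tetrahydronaphthalene-2-carboxylate | COC(=O)c1cc2c(c(OCc3ccccc3)c1OC)CCC[C@H]2[C@@H](C)CCC[C@H](C)COCc1ccccc1
F2 | step 12 | (4S)-3-[(2E,4S,8S)-9-(benzyloxy)-4,8-dimethylnon-2-enoyl]-4-phenyl-1,3-oxazolidin-2-one | O=C1OC[C@H](c2ccccc2)N1C(=O)/C=C/[C@@H](C)CCC[C@H](C)COCc1ccccc1
F3 | step 12 | methyl 3-(benzyloxy)-5-{(3S,4S,8S)-9-(benzyloxy)-4,8-dimethyl-1-oxo-1-[(4S)-2-oxo-4-phenyl-1,3-oxazolidin-3-yl]nonan-3-yl}-2-methoxy-4-(prop-2-en-1-yl)benzoate | COC(=O)c1cc([C@@H](CC(=O)N2[C@@H](c3ccccc3)COC2=O)[C@@H](C)CCC[C@H](C)COCc2ccccc2)c(CC=C)c(OCc2ccccc2)c1OC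
F4 | step 14 | (3S,4S,8S)-9-(benzyloxy)-3-[3-(benzyloxy)-2-formyl-4-methoxy-5-(methoxycarbonyl)phenyl]-4,8-dimethylnonanoic acid | COC(=O)c1cc([C@@H](CC(=O)O)[C@@H](C)CCC[C@H](C)COCc2ccccc2)c(C=O)c(OCc2ccccc2)c1OC
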